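Everything rests on cutting ring B, the orsellinate arene, at its C1–C6 bond, so that the crowded di-ortho-substituted aryl ester to ring A is formed before ring B exists. The key step folds a ring-A aryl 3,5,7-trioxooctanoate by aldol addition of chain C2 to the C7 ketone, dehydration and enolisation, which creates ring B with its C1 carboxyl, C2 and C4 hydroxyls and C6 methyl in one operation; it exploits this alternating oxygenation of ring B, the imprint of a linear tetraketide. In the precursor, ring A carries the prenyl group, its second phenol and the adjacent CH2O group tied as a di-tert-butylsilylene, and the other CH2O group as a TBDPS ether.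

Key step: step 11

Remark on the chemistry: ring A is numbered C1 and C2 (the two CH2O carbons), C3 (the phenol that is free in the target), C4 (prenyl), C5 (ester oxygen), C6 (H). Two free phenols would compete for the acylketene, so the C3 phenol is masked before the union. Aryl methyl ethers are avoided because their late cleavage would endanger the prenyl group and the benzylic C–O bonds. The target has no stereocentre. 3,5-Dihydroxybenzyl alcohol, N-methoxy-N-methylacetamide and tBu2Si(OTf)2 are assumed to be purchased (MOM = methoxymethyl, TBDPS = tert-butyldiphenylsilyl).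

Step 1
Reactants: 1 3,5-dihydroxybenzyl alcohol
Product: 2 [3,5-bis(methoxymethoxy)phenyl]methanol
Conditions: MOMCl (2.2 equiv), K2CO3, acetone, 0 °C → rt
Reagents that add atoms: chloromethyl methyl ether, COCCl
Why: Williamson-type O-alkylation in which K2CO3 deprotonates only the two phenols and not the benzylic alcohol, so the phenoxides alone should be alkylated.

Step 2
Reactants: 2 [3,5-bis(methoxymethoxy)phenyl]methanol
Product: 3 {[3,5-bis(methoxymethoxy)phenyl]methoxy}(tert-butyl)diphenylsilane
Conditions: TBDPSCl, imidazole, DMF, rt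
Reagents that add atoms: tert-butyl(chloro)diphenylsilane, CC(C)(C)[Si](Cl)(c1ccccc1)c1ccccc1
Why: Imidazole-promoted silylation of a primary alcohol, the TBDPS ether being chosen because it should survive the acidic acetal cleavage of step 4 and fall to fluoride at the end.

Step 3
Reactants: 3 {[3,5-bis(methoxymethoxy)phenyl]methoxy}(tert-butyl)diphenylsilane; 4 prenyl bromide
Product: 6 {[3,5-bis(methoxymethoxy)-4-(3-methylbut-2-en-1-yl)phenyl]methoxy}(tert-butyl)diphenylsilane, via aryllithium 5 (not isolated)
Conditions: n-BuLi, THF, 0 °C; CuI (10 mol %), then 4, −78 °C → rt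
Reagents that add atoms: none
Why: Directed ortho-metalation removes the C–H flanked by both OMOM groups (ring A C4), the most acidic and doubly coordinated site, and the aryllithium is allylated at the primary carbon of the bromide under CuI catalysis (SN2, not SN2′).

Step 4
Reactants: 6 {[3,5-bis(methoxymethoxy)-4-(3-methylbut-2-en-1-yl)phenyl]methoxy}(tert-butyl)diphenylsilane
Product: 7 5-{[(tert-butyldiphenylsilyl)oxy]methyl}-2-(3-methylbut-2-en-1-yl)benzene-1,3-diol
Conditions: HCl (aq., 2 M), MeOH/THF, rt
Reagents that add atoms: none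
Why: Acid-catalysed methanolysis of the two aryl MOM acetals, carried out while the only benzylic C–O bond is meta to both oxygens and so not prone to ionisation; dilute acid at room temperature should spare the TBDPS ether and the prenyl alkene.

Step 5
Reactants: 7 5-{[(tert-butyldiphenylsilyl)oxy]methyl}-2-(3-methylbut-2-en-1-yl)benzene-1,3-diol
Product: 8 6-{[(tert-butyldiphenylsilyl)oxy]methyl}-2,4-dihydroxy-3-(3-methylbut-2-en-1-yl)benzaldehyde
Conditions: MgCl2, Et3N, (CH2O)n (3 equiv), THF, reflux; then cold aq. HCl (1 M) work-up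
Reagents that add atoms: formaldehyde (from paraformaldehyde), C=O
Why: Magnesium-mediated ortho-formylation of a phenol (Casiraghi–Skattebøl reaction), in which formaldehyde is delivered inside the magnesium phenoxide chelate to the only free ortho carbon (C2 and C6 are equivalent by symmetry, C4 is blocked) and the formyl group then deactivates the ring against a second entry.

Step 6
Reactants: 8 6-{[(tert-butyldiphenylsilyl)oxy]methyl}-2,4-dihydroxy-3-(3-methylbut-2-en-1-yl)benzaldehyde
Product: 9 5-{[(tert-butyldiphenylsilyl)oxy]methyl}-4-(hydroxymethyl)-2-(3-methylbut-2-en-1-yl)benzene-1,3-diol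
Conditions: NaBH4, THF/MeOH, 0 °C; pH 7 phosphate buffer
Reagents that add atoms: none
Why: Chemoselective borohydride reduction of the aldehyde, with a neutral work-up so that the electron-rich hydroxybenzyl alcohol is not ionised; the triol is to be used at once.

Step 7
Reactants: 9 5-{[(tert-butyldiphenylsilyl)oxy]methyl}-4-(hydroxymethyl)-2-(3-methylbut-2-en-1-yl)benzene-1,3-diol
Product: 10 2,2-di-tert-butyl-5-{[(tert-butyldiphenylsilyl)oxy]methyl}-8-(3-methylbut-2-en-1-yl)-4H-1,3,2-benzodioxasilin-7-ol
Conditions: tBu2Si(OTf)2 (1.05 equiv), 2,6-lutidine, CH2Cl2, −78 → 0 °C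
Reagents that add atoms: di-tert-butylsilyl bis(trifluoromethanesulfonate), CC(C)(C)[Si](OS(=O)(=O)C(F)(F)F)(OS(=O)(=O)C(F)(F)F)C(C)(C)C
Why: Cyclic silylene formation as known for 1,3-diols, the bis(triflate) bridging the primary benzylic hydroxyl and the adjacent C3 phenol in a six-membered ring, while the remote C5 phenol, the weaker nucleophile under 2,6-lutidine and without a partner for ring closure, should stay free.

Step 8
Reactants: 11 2,2,6-trimethyl-4H-1,3-dioxin-4-one; 12 acetyl chloride
Product: 14 2,2-dimethyl-6-(2-oxopropyl)-4H-1,3-dioxin-4-one, via lithium dienolate 13 (not isolated)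
Conditions: LiN(SiMe3)2, THF, −78 °C; then 12 (0.5 equiv), −78 °C; aq. HCl (1 M) quench
Reagents that add atoms: none
Why: Vinylogous deprotonation at the 6-methyl group gives a lithium dienolate that is C-acylated at its exocyclic carbon, half an equivalent of chloride being used because the more acidic product consumes a second equivalent of dienolate.

Step 9
Reactants: 14 2,2-dimethyl-6-(2-oxopropyl)-4H-1,3-dioxin-4-one; 15 N-methoxy-N-methylacetamide
Product: 17 6-(2,4-dioxopentyl)-2,2-dimethyl-4H-1,3-dioxin-4-one, via dilithium dianion 16 (not isolated)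
Conditions: LiN(iPr)2 (2.2 equiv), THF, −78 °C; then 15, −78 → −20 °C; aq. HCl (1 M) quench
Reagents that add atoms: none
Why: Claisen-type acylation of a dianion, whose last-formed and least stabilised terminus (the methyl ketone carbon) adds to the Weinreb amide; the stable tetrahedral adduct prevents over-addition.

Step 10
Reactants: 10 2,2-di-tert-butyl-5-{[(tert-butyldiphenylsilyl)oxy]methyl}-8-(3-methylbut-2-en-1-yl)-4H-1,3,2-benzodioxasilin-7-ol; 17 6-(2,4-dioxopentyl)-2,2-dimethyl-4H-1,3-dioxin-4-one
Product: 19 2,2-di-tert-butyl-5-{[(tert-butyldiphenylsilyl)oxy]methyl}-8-(3-methylbut-2-en-1-yl)-4H-1,3,2-benzodioxasilin-7-yl 3,5,7-trioxooctanoate, via acylketene 18 (not isolated)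
Conditions: 17 (1.2 equiv), toluene, 110 °C; concentrate, crude 19 used directly
Reagents that add atoms: none
Why: Thermal retro-[4+2] cleavage of the dioxinone releases acetone and an unhindered acylketene, which is captured by the single free phenol of 10, so the aryl ester bond is in place before the crowded ring B exists.

Step 11
Reactants: 19 2,2-di-tert-butyl-5-{[(tert-butyldiphenylsilyl)oxy]methyl}-8-(3-methylbut-2-en-1-yl)-4H-1,3,2-benzodioxasilin-7-yl 3,5,7-trioxooctanoate
Product: 21 2,2-di-tert-butyl-5-{[(tert-butyldiphenylsilyl)oxy]methyl}-8-(3-methylbut-2-en-1-yl)-4H-1,3,2-benzodioxasilin-7-yl 2,4-dihydroxy-6-methylbenzoate, via aldol adduct 20 (not isolated)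
Conditions: Et3N, CH2Cl2, 0 °C → rt; then AcOH, rt
Reagents that add atoms: none
Why: Et3N forms the enolate at chain C2 (between the ester and the C3 ketone), which adds to the C7 methyl ketone to give the six-membered aldol 20; loss of water and enolisation of the C3 and C5 ketones then give the aromatic 2,4-dihydroxy-6-methylbenzoate. The closest known reaction type is the biomimetic aldol aromatisation of 3,5,7-triketo esters to resorcylate esters. The ring closes in a 6-(enolendo)-exo-trig mode and this forms the C1–C6 bond of ring B. No stereocentre results, since the carbinol carbon of 20 becomes the aromatic C6. The step needs the aldol closure to outrun Claisen closure of C6 onto the ester carbonyl and pyranone formation, both of which would expel the ring-A aryloxide; a mild amine base free of alkoxide or alcohol, the poor leaving-group quality of the electron-rich, ortho-substituted aryloxide and the irreversible aromatisation completed by AcOH should secure this. The silylene and TBDPS groups mask every other hydroxyl of ring A, so no internal nucleophile can attack the ester.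

Step 12
Reactants: 21 2,2-di-tert-butyl-5-{[(tert-butyldiphenylsilyl)oxy]methyl}-8-(3-methylbut-2-en-1-yl)-4H-1,3,2-benzodioxasilin-7-yl 2,4-dihydroxy-6-methylbenzoate
Product: 22 3-hydroxy-4,5-bis(hydroxymethyl)-2-(3-methylbut-2-en-1-yl)phenyl 2,4-dihydroxy-6-methylbenzoate
Conditions: HF·pyridine, pyridine, THF, 0 °C → rt
Reagents that add atoms: none
Why: Fluoride cleaves all three Si–O bonds in one operation, and pyridine-buffered HF should be neither basic enough to cleave the aryl ester nor acidic enough to ionise the hydroxybenzyl alcohol or cyclise the ortho-prenyl phenol.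

Compound list
1 | 3,5-dihydroxybenzyl alcohol | OCc1cc(O)cc(O)c1 | starting material
2 | [3,5-bis(methoxymethoxy)phenyl]methanol | COCOc1cc(CO)cc(OCOC)c1 | intermediate
3 | {[3,5-bis(methoxymethoxy)phenyl]methoxy}(tert-butyl)diphenylsilane | COCOc1cc(CO[Si](c2ccccc2)(c2ccccc2)C(C)(C)C)cc(OCOC)c1 | intermediate
4 | prenyl bromide (1-bromo-3-methylbut-2-ene) | CC(C)=CCBr | starting material
5 | {4-{[(tert-butyldiphenylsilyl)oxy]methyl}-2,6-bis(methoxymethoxy)phenyl}lithium | [Li]c1c(OCOC)cc(CO[Si](c2ccccc2)(c2ccccc2)C(C)(C)C)cc1OCOC | intermediate (not isolated)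
6 | {[3,5-bis(methoxymethoxy)-4-(3-methylbut-2-en-1-yl)phenyl]methoxy}(tert-butyl)diphenylsilane | COCOc1cc(CO[Si](c2ccccc2)(c2ccccc2)C(C)(C)C)cc(OCOC)c1CC=C(C)C | intermediate
7 | 5-{[(tert-butyldiphenylsilyl)oxy]methyl}-2-(3-methylbut-2-en-1-yl)benzene-1,3-diol | Oc1cc(CO[Si](c2ccccc2)(c2ccccc2)C(C)(C)C)cc(O)c1CC=C(C)C | intermediate
8 | 6-{[(tert-butyldiphenylsilyl)oxy]methyl}-2,4-dihydroxy-3-(3-methylbut-2-en-1-yl)benzaldehyde | O=Cc1c(CO[Si](c2ccccc2)(c2ccccc2)C(C)(C)C)cc(O)c(CC=C(C)C)c1O | intermediate
9 | 5-{[(tert-butyldiphenylsilyl)oxy]methyl}-4-(hydroxymethyl)-2-(3-methylbut-2-en-1-yl)benzene-1,3-diol | OCc1c(CO[Si](c2ccccc2)(c2ccccc2)C(C)(C)C)cc(O)c(CC=C(C)C)c1O | intermediate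
10 | 2,2-di-tert-butyl-5-{[(tert-butyldiphenylsilyl)oxy]methyl}-8-(3-methylbut-2-en-1-yl)-4H-1,3,2-benzodioxasilin-7-ol | CC(C)=CCc1c(O)cc(CO[Si](c2ccccc2)(c2ccccc2)C(C)(C)C)c2CO[Si](C(C)(C)C)(C(C)(C)C)Oc12 | intermediate
11 | 2,2,6-trimethyl-4H-1,3-dioxin-4-one | CC1=CC(=O)OC(C)(C)O1 | starting material
12 | acetyl chloride | CC(=O)Cl | starting material
13 | lithium 2,2-dimethyl-6-methylidene-6H-1,3-dioxin-4-olate (dienolate of 11) | C=C1C=C(O[Li])OC(C)(C)O1 | intermediate (not isolated)
14 | 2,2-dimethyl-6-(2-oxopropyl)-4H-1,3-dioxin-4-one | CC(=O)CC1=CC(=O)OC(C)(C)O1 | intermediate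
15 | N-methoxy-N-methylacetamide | CON(C)C(C)=O | starting material
16 | dilithium dianion of 14 (enolates at the ring carbonyl and at the methyl ketone) | C=C(O[Li])C=C1C=C(O[Li])OC(C)(C)O1 | intermediate (not isolated)
17 | 6-(2,4-dioxopentyl)-2,2-dimethyl-4H-1,3-dioxin-4-one | CC(=O)CC(=O)CC1=CC(=O)OC(C)(C)O1 | intermediate
18 | 3,5,7-trioxooct-1-en-1-one (acylketene) | CC(=O)CC(=O)CC(=O)C=C=O | intermediate (not isolated)
19 | 2,2-di-tert-butyl-5-{[(tert-butyldiphenylsilyl)oxy]methyl}-8-(3-methylbut-2-en-1-yl)-4H-1,3,2-benzodioxasilin-7-yl 3,5,7-trioxooctanoate | CC(=O)CC(=O)CC(=O)CC(=O)Oc1cc(CO[Si](c2ccccc2)(c2ccccc2)C(C)(C)C)c2CO[Si](C(C)(C)C)(C(C)(C)C)Oc2c1CC=C(C)C | intermediate (key-step precursor)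
20 | the same ring-A aryl ester of 2-hydroxy-2-methyl-4,6-dioxocyclohexane-1-carboxylic acid (aldol adduct, configuration undefined and lost on aromatisation) | CC1(O)CC(=O)CC(=O)C1C(=O)Oc1cc(CO[Si](c2ccccc2)(c2ccccc2)C(C)(C)C)c2CO[Si](C(C)(C)C)(C(C)(C)C)Oc2c1CC=C(C)C | intermediate (not isolated)
21 | 2,2-di-tert-butyl-5-{[(tert-butyldiphenylsilyl)oxy]methyl}-8-(3-methylbut-2-en-1-yl)-4H-1,3,2-benzodioxasilin-7-yl 2,4-dihydroxy-6-methylbenzoate | Cc1cc(O)cc(O)c1C(=O)Oc1cc(CO[Si](c2ccccc2)(c2ccccc2)C(C)(C)C)c2CO[Si](C(C)(C)C)(C(C)(C)C)Oc2c1CC=C(C)C | intermediate (key-step product)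
22 | 3-hydroxy-4,5-bis(hydroxymethyl)-2-(3-methylbut-2-en-1-yl)phenyl 2,4-dihydroxy-6-methylbenzoate | CC(C)=CCc1c(OC(=O)c2c(C)cc(O)cc2O)cc(CO)c(CO)c1O | target

Total step count: 12 (steps 1–7 for ring A, steps 8–9 for the diketo-dioxinone, steps 10–12 for union, ring B formation and deprotection).
Longest linear sequence: 10 steps (1–7, then 10, 11, 12).

Steps most likely to fail

Step 11. The triketo chain may expel the ring-A aryloxide faster than C2 adds to C7, either by Claisen closure of C6 onto the ester carbonyl or by O-cyclisation to a 4-hydroxy-2-pyranone; the same loss may begin during the hot capture of step 10. The fallback sets out from 17 and 10 and closes the ring while the carboxyl is still masked in the dioxinone, where there is no leaving group. Et3N in CH2Cl2 followed by acid should turn 17 into 7-hydroxy-2,2,5-trimethyl-4H-1,3-benzodioxin-4-one F1 (aldol of the dioxinone C5 onto the terminal ketone, then aromatisation). TBSCl and imidazole would give 7-[(tert-butyldimethylsilyl)oxy]-2,2,5-trimethyl-4H-1,3-benzodioxin-4-one F2. The sodium phenoxide of 10 (NaH, THF) would then open F2 at its carbonyl with loss of acetone to give 2,2-di-tert-butyl-5-{[(tert-butyldiphenylsilyl)oxy]methyl}-8-(3-methylbut-2-en-1-yl)-4H-1,3,2-benzodioxasilin-7-yl 4-[(tert-butyldimethylsilyl)oxy]-2-hydroxy-6-methylbenzoate F3. HF·pyridine as in step 12 removes all silyl groups, and the fallback rejoins the route at 22.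

Step 7. The bis(triflate) may silylate the lone C5 phenol and give open or bridged silyl ethers, and the electron-rich hydroxybenzyl alcohol of 9 may ionise and oligomerise on handling. The fallback sets out from 8 and blocks the competing phenol first. Allyl bromide and K2CO3 in acetone should alkylate only the phenol para to the formyl group, the ortho phenol being held in a hydrogen bond, to give 4-(allyloxy)-6-{[(tert-butyldiphenylsilyl)oxy]methyl}-2-hydroxy-3-(3-methylbut-2-en-1-yl)benzaldehyde F4. NaBH4 would give 5-(allyloxy)-3-{[(tert-butyldiphenylsilyl)oxy]methyl}-2-(hydroxymethyl)-6-(3-methylbut-2-en-1-yl)phenol F5, which has one phenol only and a less electron-rich ring. tBu2Si(OTf)2 and 2,6-lutidine would give 7-(allyloxy)-2,2-di-tert-butyl-5-{[(tert-butyldiphenylsilyl)oxy]methyl}-8-(3-methylbut-2-en-1-yl)-4H-1,3,2-benzodioxasiline F6. Pd(PPh3)4 and morpholine then remove the allyl group, and the fallback rejoins the route at 10.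

Step 5. A second formylation at the remaining ortho position, or methylene-bridged condensation of the very electron-rich resorcinol with formaldehyde, may consume the material. The fallback sets out from 6 and introduces the formyl group before the phenols are freed, by directed ortho-metalation. s-BuLi and TMEDA in Et2O at −78 °C would lithiate 6 ortho to a MOM ether (the only ring C–H left, C2 and C6 being equivalent), and DMF would give 6-{[(tert-butyldiphenylsilyl)oxy]methyl}-2,4-bis(methoxymethoxy)-3-(3-methylbut-2-en-1-yl)benzaldehyde F7. The HCl/MeOH treatment of step 4 then removes both acetals, and the fallback rejoins the route at 8.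

Further compounds
F1 | step 11 | 7-hydroxy-2,2,5-trimethyl-4H-1,3-benzodioxin-4-one | Cc1cc(O)cc2OC(C)(C)OC(=O)c12
F2 | step 11 | 7-[(tert-butyldimethylsilyl)oxy]-2,2,5-trimethyl-4H-1,3-benzodioxin-4-one | Cc1cc(O[Si](C)(C)C(C)(C)C)cc2OC(C)(C)OC(=O)c12
F3 | step 11 | 2,2-di-tert-butyl-5-{[(tert-butyldiphenylsilyl)oxy]methyl}-8-(3-methylbut-2-en-1-yl)-4H-1,3,2-benzodioxasilin-7-yl 4-[(tert-butyldimethylsilyl)oxy]-2-hydroxy-6-methylbenzoate | Cc1cc(O[Si](C)(C)C(C)(C)C)cc(O)c1C(=O)Oc1cc(CO[Si](c2ccccc2)(c2ccccc2)C(C)(C)C)c2CO[Si](C(C)(C)C)(C(C)(C)C)Oc2c1CC=C(C)C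
F4 | step 7 | 4-(allyloxy)-6-{[(tert-butyldiphenylsilyl)oxy]methyl}-2-hydroxy-3-(3-methylbut-2-en-1-yl)benzaldehyde | O=Cc1c(CO[Si](c2ccccc2)(c2ccccc2)C(C)(C)C)cc(OCC=C)c(CC=C(C)C)c1O
F5 | step 7 | 5-(allyloxy)-3-{[(tert-butyldiphenylsilyl)oxy]methyl}-2-(hydroxymethyl)-6-(3-methylbut-2-en-1-yl)phenol | OCc1c(CO[Si](c2ccccc2)(c2ccccc2)C(C)(C)C)cc(OCC=C)c(CC=C(C)C)c1O
F6 | step 7 | 7-(allyloxy)-2,2-di-tert-butyl-5-{[(tert-butyldiphenylsilyl)oxy]methyl}-8-(3-methylbut-2-en-1-yl)-4H-1,3,2-benzodioxasiline | C=CCOc1cc(CO[Si](c2ccccc2)(c2ccccc2)C(C)(C)C)c2CO[Si](C(C)(C)C)(C(C)(C)C)Oc2c1CC=C(C)C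
F7 | step 5 | 6-{[(tert-butyldiphenylsilyl)oxy]methyl}-2,4-bis(methoxymethoxy)-3-(3-methylbut-2-en-1-yl)benzaldehyde | O=Cc1c(CO[Si](c2ccccc2)(c2ccccc2)C(C)(C)C)cc(OCOC)c(CC=C(C)C)c1OCOC
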